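As the chemist at this bench I had these runs before me, and one flask still to come, Sunday's, which is charged with X as well as J and E.

| flask | J | E | X | time |
|---|---|---|---|---|
| Thursday's | 0.200 M | 0.0100 M |  |  |
| Saturday's | 0.100 M | 0.0100 M |  |  |
| Tuesday's | 0.200 M | 0.0150 M |  |  |
| Wednesday's | 0.400 M | 0.0100 M |  |  |
| Sunday's | 0.200 M | 0.0100 M | 0.0600 M | 120 h |

| Thursday's run: time / h | Thursday's run: [X] / M | Saturday's run: time / h | Saturday's run: [X] / M | Tuesday's run: time / h | Tuesday's run: [X] / M | Wednesday's run: time / h | Wednesday's run: [X] / M |
|---|---|---|---|---|---|---|---|
| 4.8 | 0.0054 | 4.8 | 0.0048 | 4.8 | 0.0099 | 4.8 | 0.0059 |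
| 9.1 | 0.0105 | 9.1 | 0.0095 | 9.1 | 0.0177 | 9.1 | 0.0116 |
| 17 | 0.0187 | 17 | 0.0187 | 17 | 0.0320 | 17 | 0.0225 |
| 33 | 0.0376 | 33 | 0.0311 | 33 | 0.0596 | 33 | 0.0396 |
| 63 | 0.0644 | 63 | 0.0553 | 63 | 0.1032 | 63 | 0.0676 |
| 120 | 0.1018 | 120 | 0.0814 | 120 | 0.1598 | 120 | 0.1098 |

(scatter of a reading: 6 × 10⁻⁴ M)

- Overall: J -> X, with E as catalyst.
- Constant volume, constant temperature.
- Readings of a species count what is bound in complexes too.
- An order is taken over about fifteen percent of the charge, up and down.
- A share of X counts the X that was charged too.

* order of the initial rate in [J], near the charge of the Thursday's run, the rate being that where two percent of its J are X (one fixed amount of X, the same in the runs compared)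
* order of the initial rate in [E], near the charge of the Thursday's run, the rate being that where two percent of its J are X
* the Saturday's run starts with 0.100 M less of J than the Thursday's run, and with no X. Compared where both hold the same amount of J, once fifteen percent of what the Saturday's run was charged with has turned into X, is the Saturday's run faster, slower or alike (within a tenth)?
* X in the Sunday's run at 120 h, as a share of the J charged

I looked first at what J does. At 33 h Wednesday's run, charged with 0.400 M of J, held 0.0396 M of X, and Saturday's run, charged with 0.100 M, held 0.0311 M. A factor of 4.00 in J had moved the X by a factor of 1.27, so in these early hours the rate followed J weakly, and two flasks of equal J could be compared by their catalyst.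

Thursday's and Tuesday's runs have the same J, and their charges of E differ by a factor of 1.50. I added up the first 4 readings of each run to keep the scatter small, and Tuesday's sum stood at 1.65 times Thursday's, which is more than the factor of the charges.

So I wrote the balance of E, which is charged in a smaller amount than J: E charged equals E at work plus a fixed amount that does no work from the start. That the amount is fixed was my assumption, and so was leaving out any E lost during those hours; two charges of E give one ratio, and one ratio gave me no test of either. If the rate goes with E at work, that ratio is 0.0150 M less the amount over 0.0100 M less the amount. This gives the dead dose, the amount of charged E that does no work, as a reading of 0.00232 M, and it leaves 0.00768 M at work in Thursday's run. A small rise in the charge lands wholly on the E at work, so the order in E is the charge over the charge less the dead dose, which for Thursday's run I reckoned at 1.30.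

The forecast, made from the same runs, gave 0.1 for the order in J, 1.25 for the order in E, faster for Saturday's run at equal J, and 80.5% for Sunday's run, on the ground that “The runs fit a catalyst that dies with time, not product inhibition”. Its order in E stood below mine.

The simulation gave 0.12 for the order in J, which the forecast had too low, 1.3 for the order in E, faster for Saturday's run, and 81.2% for Sunday's run.

    E + J ⇌ EJ (18.72 M⁻¹ h⁻¹, 0.2880 h⁻¹)
    EJ → X + E (0.1840 h⁻¹)
    EJ → Qi + J (0.007020 h⁻¹)
    E + Ez → Qi

In Thursday's run Ez, a stoichiometric poison, took up E at once at the start, and what stayed, by my reading 0.00768 M, passed between E and EJ, with EJ giving X at 0.184 h⁻¹ and falling to Qi + J at 0.00702 h⁻¹ for as long as EJ was there, which comes to 26.2 X for each E lost. In Wednesday's run, charged with the same 0.0100 M of E, that count and the dead dose give 0.201 M of X over the whole life of the catalyst, and the X made there came to 0.200 M at 707 h.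

(All runs stem from a simulated flask from invented constants, and the scatter is random.)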